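**Assumption:** the SMILES carries no stereodescriptor and the molecule has no stereogenic centre, so the target is made as drawn, without a defined sense of twist of the strained cyclophane and without enantiocontrol.

**Ring labels:** ring A = methoxy-bearing ring; ring B = chlorophenol ring carrying the CH2CH2 bridge; ring C = 4-alkylphenol ring; ring D = chlorophenol ring carrying the formyl (later phenanthrene) carbon.

## Retrosynthetic overview

1. Target ⇐ 16-membered macrocyclic Z-stilbene: the central phenanthrene ring is closed last by oxidative 6π photocyclisation (ring A–ring D bond).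
2. Macrocyclic Z-stilbene ⇐ seco-dialdehyde (rings D–C–B–A) by McMurry macrocyclisation.
3. Seco-dialdehyde ⇐ ring B aryl bromide + ring A boronic acid (Suzuki coupling, ring A–ring B axis).
4. Ring C–ring D 2,2'-biphenol ⇐ bibenzyl diphenol + 3-chloro-4-hydroxybenzaldehyde: the strategic bond is a C–O bond (para-quinol aryl ether), relayed in the same flask by a [3,3] shift to the biaryl bond.
5. Bibenzyl ⇐ 2-bromo-4-chloroanisole (formylation between the halogens), benzylic phosphonate olefination, C=C reduction, demethylation. Ring order: macrocycle first, central phenanthrene ring last.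

## Route

**Step 1**
Reactants: 1 2-bromo-4-chloro-1-methoxybenzene (2-bromo-4-chloroanisole)
Product: 3 2-bromo-6-chloro-3-methoxybenzaldehyde, via aryllithium 2 (not isolated)
Conditions: LiN(iPr)2 (1.1 equiv), THF, −78 °C, 1 h; DMF (2 equiv), −78 °C to 0 °C; aq. HCl
Reagents that add atoms: N,N-dimethylformamide (DMF), CN(C)C=O
Why: Deprotonative metalation with an amide base removes the most acidic ring hydrogen, the one flanked by bromine and chlorine (no halogen–metal exchange at −78 °C), and the aryllithium is formylated by DMF.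

**Step 2**
Reactants: 3 2-bromo-6-chloro-3-methoxybenzaldehyde; 4 diethyl [(4-methoxyphenyl)methyl]phosphonate
Product: 5 2-bromo-4-chloro-1-methoxy-3-[(E)-2-(4-methoxyphenyl)ethenyl]benzene
Conditions: 4 (1.2 equiv), KOtBu (1.3 equiv), THF, 0 °C; then 3, 0 °C to rt
Reagents that add atoms: none
Why: Horner–Wadsworth–Emmons olefination of the non-enolisable aldehyde with the benzylic phosphonate anion gives the E-stilbene, whose geometry is irrelevant because the alkene is reduced next.

**Step 3**
Reactants: 5 2-bromo-4-chloro-1-methoxy-3-[(E)-2-(4-methoxyphenyl)ethenyl]benzene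
Product: 6 2-bromo-4-chloro-1-methoxy-3-[2-(4-methoxyphenyl)ethyl]benzene
Conditions: TsNHNH2 (8 equiv, in portions), NaOAc (10 equiv), DME/H2O, reflux
Reagents that add atoms: none
Why: Diimide reduction (diimide generated from the sulfonyl hydrazide) saturates the C=C bond without touching the aryl bromide or chloride, which a palladium-catalysed hydrogenation would endanger.

**Step 4**
Reactants: 6 2-bromo-4-chloro-1-methoxy-3-[2-(4-methoxyphenyl)ethyl]benzene
Product: 7 2-bromo-4-chloro-3-[2-(4-hydroxyphenyl)ethyl]phenol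
Conditions: BBr3 (4 equiv), CH2Cl2, −78 °C to rt; H2O
Reagents that add atoms: none
Why: Lewis-acid aryl methyl ether cleavage with BBr3 frees both phenols before the ring A methyl ether, which must survive to the target, enters the route.

**Step 5**
Reactants: 7 2-bromo-4-chloro-3-[2-(4-hydroxyphenyl)ethyl]phenol; 8 3-chloro-4-hydroxybenzaldehyde
Product: 11 3-chloro-5-{5-[2-(2-bromo-6-chloro-3-hydroxyphenyl)ethyl]-2-hydroxyphenyl}-4-hydroxybenzaldehyde, via quinol aryl ether 9 (not isolated), via bis-dienone 10 (not isolated)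
Conditions: 8 (4 equiv), PhI(OCOCF3)2 (1.0 equiv, slow addition), (CF3)2CHOH/CH2Cl2 (4:1), −40 °C; then 45 °C, 3 h
Reagents that add atoms: none
Why: Proposed new method: a dearomative C–O cross-coupling with sigmatropic relay, in which the trivalent-iodine reagent oxidises only the electron-rich 4-alkylphenol ring C of 7 (the bromo-chloro ring B is deactivated) to a phenoxonium-type species, the electron-poor phenol 8 (not oxidisable, para position blocked, poor carbon nucleophile) traps it through oxygen at the para carbon to give 9 at −40 °C, and after the oxidant is spent warming triggers a [3,3] Claisen-type shift (helped by the CF3CO2H released and by the weak doubly allylic C–O bond to a good aryloxide leaving group) that forms the ortho,ortho' C–C bond and, after double tautomerisation of 10, the 2,2'-biphenol (only one ortho position of 8 is free and the two of ring C are equivalent); the closest known reactions are the oxidative dearomatisation of 4-alkylphenols with oxygen nucleophiles to para-quinol ethers, the acid-catalysed [3,3] rearrangement of quinone-monoketal-derived mixed aryl ketals to 2,2'-dioxygenated biaryls and the aromatic Claisen rearrangement, but capture of a 4-alkylphenoxonium by a phenol oxygen with relay to a biphenol has not been shown.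

**Step 6**
Reactants: 11 3-chloro-5-{5-[2-(2-bromo-6-chloro-3-hydroxyphenyl)ethyl]-2-hydroxyphenyl}-4-hydroxybenzaldehyde; 12 (4-formyl-2-methoxyphenyl)boronic acid
Product: 13 4-[3-chloro-2-(2-{3-(3-chloro-5-formyl-2-hydroxyphenyl)-4-hydroxyphenyl}ethyl)-6-hydroxyphenyl]-3-methoxybenzaldehyde
Conditions: 12 (1.4 equiv), Pd(OAc)2 (5 mol %), SPhos (10 mol %), K3PO4 (5 equiv), 1,4-dioxane/H2O (5:1), 80 °C
Reagents that add atoms: none
Why: Suzuki–Miyaura coupling at the only C–Br bond, since oxidative addition to zerovalent palladium is much faster there than at the two electron-rich C–Cl bonds, with a bulky biarylphosphine that tolerates free phenols and the tri-ortho-substituted axis.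

**Step 7**
Reactants: 13 4-[3-chloro-2-(2-{3-(3-chloro-5-formyl-2-hydroxyphenyl)-4-hydroxyphenyl}ethyl)-6-hydroxyphenyl]-3-methoxybenzaldehyde
Product: 14 16-membered macrocyclic Z-stilbene (the two formyl carbons of 13 joined as a Z CH=CH bridge between ring A and ring D)
Conditions: TiCl4 (12 equiv), Zn dust (24 equiv), pyridine (6 equiv), THF, reflux; 13 added over 20 h (final 1 mM)
Reagents that add atoms: none
Why: Intramolecular McMurry coupling under high dilution, where the rigid tetra-aryl frame lets the 16-membered ring close only as the Z alkene and the aryl chlorides and titanium-bound phenoxides survive low-valent titanium.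

**Step 8**
Reactants: 14 16-membered macrocyclic Z-stilbene
Product: 16 target CNP0310669.0, via dihydrophenanthrene 15 (not isolated)
Conditions: hν (medium-pressure Hg lamp, Pyrex, λ > 300 nm), I2 (1.1 equiv), propylene oxide (50 equiv), degassed toluene (0.5 mM), rt
Reagents that add atoms: none
Why: Mallory oxidative photocyclisation, a conrotatory 6π closure of the Z-stilbene to the trans-4a,4b-dihydrophenanthrene that I2 dehydrogenates while propylene oxide traps HI; the macrocycle holds the inner carbon of ring D next to ring A, and closure at the ring A carbon para to methoxy avoids a bay methoxy group.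

## Compound list

1 | 2-bromo-4-chloro-1-methoxybenzene | COc1ccc(Cl)cc1Br | starting material
2 | (2-bromo-6-chloro-3-methoxyphenyl)lithium | COc1ccc(Cl)c([Li])c1Br | intermediate
3 | 2-bromo-6-chloro-3-methoxybenzaldehyde | COc1ccc(Cl)c(C=O)c1Br | intermediate
4 | diethyl [(4-methoxyphenyl)methyl]phosphonate | CCOP(=O)(Cc1ccc(OC)cc1)OCC | starting material
5 | 2-bromo-4-chloro-1-methoxy-3-[(E)-2-(4-methoxyphenyl)ethenyl]benzene | COc1ccc(/C=C/c2c(Cl)ccc(OC)c2Br)cc1 | intermediate
6 | 2-bromo-4-chloro-1-methoxy-3-[2-(4-methoxyphenyl)ethyl]benzene | COc1ccc(CCc2c(Cl)ccc(OC)c2Br)cc1 | intermediate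
7 | 2-bromo-4-chloro-3-[2-(4-hydroxyphenyl)ethyl]phenol | Oc1ccc(CCc2c(Cl)ccc(O)c2Br)cc1 | intermediate
8 | 3-chloro-4-hydroxybenzaldehyde | O=Cc1ccc(O)c(Cl)c1 | starting material
9 | 4-({1-[2-(2-bromo-6-chloro-3-hydroxyphenyl)ethyl]-4-oxocyclohexa-2,5-dien-1-yl}oxy)-3-chlorobenzaldehyde (quinol aryl ether) | O=Cc1ccc(OC2(CCc3c(Cl)ccc(O)c3Br)C=CC(=O)C=C2)c(Cl)c1 | intermediate
10 | 5-chloro-3-{3-[2-(2-bromo-6-chloro-3-hydroxyphenyl)ethyl]-6-oxocyclohexa-2,4-dien-1-yl}-4-oxocyclohexa-1,5-diene-1-carbaldehyde (bis-dienone, diastereomer mixture, both CH centres lost on tautomerisation) | O=C1C=CC(CCc2c(Cl)ccc(O)c2Br)=CC1C1C=C(C=O)C=C(Cl)C1=O | intermediate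
11 | 3-chloro-5-{5-[2-(2-bromo-6-chloro-3-hydroxyphenyl)ethyl]-2-hydroxyphenyl}-4-hydroxybenzaldehyde | O=Cc1cc(Cl)c(O)c(c1)-c1cc(CCc2c(Cl)ccc(O)c2Br)ccc1O | intermediate
12 | (4-formyl-2-methoxyphenyl)boronic acid | COc1cc(C=O)ccc1B(O)O | starting material
13 | 4-[3-chloro-2-(2-{3-(3-chloro-5-formyl-2-hydroxyphenyl)-4-hydroxyphenyl}ethyl)-6-hydroxyphenyl]-3-methoxybenzaldehyde | COc1cc(C=O)ccc1-c1c(O)ccc(Cl)c1CCc1ccc(O)c(c1)-c1cc(C=O)cc(Cl)c1O | intermediate
14 | 16-membered macrocyclic Z-stilbene (Z CH=CH between ring A and ring D; rings A–B and C–D joined as biaryls, rings B–C by CH2CH2) | COc1cc2/C=C\c3cc(Cl)c(O)c(c3)-c3cc(CCc4c(Cl)ccc(O)c4-c1cc2)ccc3O | intermediate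
15 | trans-4a,4b-dihydrophenanthrene photoproduct (racemic; new sp3 CH carbons are the ring A carbon para to methoxy and the ring D carbon between the alkene carbon and ring C) | COC1=CC2=CC=C3C=C(Cl)C(O)=C4[C@H]3[C@@H]2C=C1-c1c(O)ccc(Cl)c1CCc1ccc(O)c4c1 | intermediate
16 | CNP0310669.0 (7-chloro-6-hydroxy-2-methoxyphenanthrene bridged from C-3 through ring B, CH2CH2 and ring C to C-5) | COc1cc2ccc3cc(Cl)c(O)c4c3c2cc1-c1c(O)ccc(Cl)c1CCc1ccc(O)c-4c1 | target

## Summary

Total step count: 8. Longest linear sequence: 8 steps (from 1; compounds 4, 8 and 12 are bought).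

**Steps most likely to fail**

Step 5 (proposed new step). The phenoxonium could be trapped by trifluoroacetate, lose a benzylic proton to a quinone methide, or the quinol ether could ionise without C–C collapse. Fallback with known chemistry, setting out from 7 and coming back at 11: ring C is iodinated ortho to its hydroxyl with N-iodosuccinimide (1.0 equiv, TsOH cat., MeCN, 0 °C; the halogenated ring B is far less reactive) to give 2-bromo-4-chloro-3-[2-(4-hydroxy-3-iodophenyl)ethyl]phenol F1. Separately, commercial 3-bromo-5-chloro-4-hydroxybenzaldehyde is borylated (B2pin2, PdCl2(dppf), KOAc, dioxane, 90 °C) to 3-chloro-4-hydroxy-5-(4,4,5,5-tetramethyl-1,3,2-dioxaborolan-2-yl)benzaldehyde F2. Suzuki coupling of F1 with F2 at the C–I bond (Pd(PPh3)4, K2CO3, DME/H2O, 60 °C; the di-ortho-substituted C–Br bond is left alone at this temperature) gives 11.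

Step 7. Three free phenols consume low-valent titanium, and pinacols or oligomers may dominate. Fallback setting out from 13 and coming back at 14: double Wittig methylenation (Ph3PCH3Br/KOtBu, 8 equiv to cover the phenoxides, THF, 0 °C to rt) gives 4-[3-chloro-2-(2-{3-(3-chloro-5-ethenyl-2-hydroxyphenyl)-4-hydroxyphenyl}ethyl)-6-hydroxyphenyl]-1-ethenyl-3-methoxybenzene F3. Ring-closing metathesis (second-generation Grubbs catalyst RuCl2(=CHPh)(H2IMes)(PCy3), 10 mol %, toluene, 1 mM, 80 °C, ethene purged) then closes the stilbene ring to 14; the ring strain admits only the Z alkene.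

Step 8. The closure builds the strained 12-membered inner ring, may occur at the ring A carbon next to methoxy instead, and iodine may attack the free phenols. Fallback setting out from 11 and coming back at 16: Suzuki coupling as in step 6, but with 2,5-dimethoxy-4-(4,4,5,5-tetramethyl-1,3,2-dioxaborolan-2-yl)benzaldehyde F4 (from commercial 4-bromo-2,5-dimethoxybenzaldehyde, B2pin2, PdCl2(dppf), KOAc), gives 4-[3-chloro-2-(2-{3-(3-chloro-5-formyl-2-hydroxyphenyl)-4-hydroxyphenyl}ethyl)-6-hydroxyphenyl]-2,5-dimethoxybenzaldehyde F5. McMurry coupling as in step 7 gives the macrocyclic Z-stilbene carrying an extra methoxy group on the ring A carbon ortho to the alkene F6. Irradiation without any oxidant (degassed t-BuOH/toluene, λ > 300 nm) closes onto the methoxy-bearing carbon and the dihydrophenanthrene loses methanol (eliminative, non-oxidative photocyclisation of an ortho-methoxystilbene). This fixes the ring A regiochemistry, needs no iodine, and gives 16.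

## Further compounds

F1 | step 5 | 2-bromo-4-chloro-3-[2-(4-hydroxy-3-iodophenyl)ethyl]phenol | Oc1ccc(CCc2c(Cl)ccc(O)c2Br)cc1I
F2 | step 5 | 3-chloro-4-hydroxy-5-(4,4,5,5-tetramethyl-1,3,2-dioxaborolan-2-yl)benzaldehyde | O=Cc1cc(Cl)c(O)c(c1)B1OC(C)(C)C(C)(C)O1
F3 | step 7 | 4-[3-chloro-2-(2-{3-(3-chloro-5-ethenyl-2-hydroxyphenyl)-4-hydroxyphenyl}ethyl)-6-hydroxyphenyl]-1-ethenyl-3-methoxybenzene | COc1cc(C=C)ccc1-c1c(O)ccc(Cl)c1CCc1ccc(O)c(c1)-c1cc(C=C)cc(Cl)c1O
F4 | step 8 | 2,5-dimethoxy-4-(4,4,5,5-tetramethyl-1,3,2-dioxaborolan-2-yl)benzaldehyde | COc1cc(B2OC(C)(C)C(C)(C)O2)c(OC)cc1C=O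
F5 | step 8 | 4-[3-chloro-2-(2-{3-(3-chloro-5-formyl-2-hydroxyphenyl)-4-hydroxyphenyl}ethyl)-6-hydroxyphenyl]-2,5-dimethoxybenzaldehyde | COc1cc(C=O)c(OC)cc1-c1c(O)ccc(Cl)c1CCc1ccc(O)c(c1)-c1cc(C=O)cc(Cl)c1O
F6 | step 8 | 16-membered macrocyclic Z-stilbene with an extra methoxy group on the ring A carbon ortho to the alkene | COc1cc2/C=C\c3cc(Cl)c(O)c(c3)-c3cc(CCc4c(Cl)ccc(O)c4-c1cc2OC)ccc3O
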